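## The problem

The target is a 2-arylbenzofuran. C2 of a 6-hydroxybenzofuran is joined to C1' of a benzene ring that carries prenyl (3-methylbut-2-enyl) groups at C2' and C6', a free hydroxyl at C3', a methoxy group at C5', and hydrogen only at C4'. There is no stereocentre, so the synthesis has to solve placement, not configuration. The C2–C1' bond is flanked on both sides by prenyl groups, and the oxygens at C3' and C5', equivalent but for the methyl group, must end up different. On a preformed arene both tasks are awkward: coupling at a di-ortho-substituted carbon is slow, and electrophilic prenylation of a 5-arylresorcinol would favour the open C4' position between the oxygens. The fragile groups are the two trisubstituted alkenes, the two electron-rich phenols and the benzofuran C2=C3 bond; acid closes the C2' prenyl group onto the C3' hydroxyl to give a chroman, and hydrogenation, quinone oxidants and electrophilic halogen attack the alkenes. The feature that opens a way round the crowding is the 1,3-relationship of the oxygens at C3' and C5' with unsubstituted C4' between them. This is the pattern of a cyclohexane-1,3-dione, and because the ring without its O-methyl group has a mirror plane through C1' and C4', that dione is symmetric. The six ring carbons then divide into a four-carbon enone unit (C4'–C3'–C2'–C1') and a two-carbon malonate unit (C6'–C5'), so every substituent can be delivered on an acyclic or sp3 carbon. The price is one oxidation level: the carbocycle is formed as a dione and must be dehydrogenated once in the presence of both prenyl groups.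

## Retrosynthesis

**22 to 21.** The last bond cut is the O–CH2 bond of a methoxymethyl acetal on O6 of the benzofuran. The benzofuranol must be masked because the route uses an aryllithium, hot ethoxide, hydroxide and an amide base. A benzyl ether is excluded because hydrogenolysis would saturate the prenyl groups, a silyl ether would not survive the alkoxide steps, and a methyl ether could not be distinguished from the C5' methoxy group. Precursor 21 differs from 22 only by this acetal. The forward step must open the acetal without protonating the alkene next to the free C3' hydroxyl.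

**21 to 16.** No skeletal bond is cut here; two hydrogens are returned to C1' and C6', so the arene is seen as a dehydrogenated 3-methoxycyclohex-2-enone 16. The neighbouring cuts, the C2–C1' bond or the two aryl–prenyl bonds on an intact arene, would all act at the most hindered aromatic positions. In 16 the same three substituents sit on sp3 carbons, and its three uncontrolled stereocentres disappear on aromatisation. The forward reaction must be a single dehydrogenation that leaves two trisubstituted alkenes alone, which points to enolate chemistry (selenoxide elimination) rather than quinone or noble-metal dehydrogenation.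

**16 to 15.** The O–CH3 bond is cut. Dione 15 has two equivalent carbonyl groups, so mono-O-methylation can give only one constitution. This is the point at which the C3' and C5' oxygens become different, without a protecting group. The forward step must methylate on oxygen under non-acidic conditions, since the acetal is present.

**15 to 13.** An ethoxycarbonyl group is returned to the prenyl-bearing carbon C6'. It is the activating group that makes the ring-forming chemistry possible and is removed by saponification and decarboxylation. The ester does not complicate 13, because it is carried by one of the two building blocks.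

**13 to 9 and 11 (key disconnection).** Two ring bonds are cut: C1'–C6' (conjugate addition) and C4'–C5' (Claisen acylation). This opens the carbocycle to enone 9 and diethyl prenylmalonate 11. Compared with any disconnection of the arene itself, this one places both prenyl groups and the benzofuranyl group before the ring exists, and both partners are simple and acyclic. The forward reaction needs 1,4-addition of a hindered but soft carbanion and closure through the methyl-ketone enolate.

**9 to 4 and 8.** The trisubstituted C=C bond of the enone is cut to aldehyde 4 and the alpha-prenylated beta-ketophosphonate 8. A direct aldol condensation of the parent methyl ketone would react at its methyl group under base, and the acidic variant that reacts at the methylene would endanger the alkene and the acetal. The phosphonate fixes the site of condensation. The alkene geometry matters little, because that double bond is consumed in the key step.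

**8 to 5 and 6; 11 to 10 and 6; 4 to 2 to 1.** Phosphonate 8 and malonate 11 each arise by one C-alkylation of a commercial active-methylene compound (5 or 10) with prenyl bromide 6. Aldehyde 4 comes from commercial benzofuran-6-ol 1 by protection to 2 and formylation at C2, the most acidic position of the benzofuran, so the heterocycle is bought rather than built.

## Roads not taken

**Alternative 1:** The furan C2=C3 bond is cut. The precursor is the aryl ester A1, made from a 2-hydroxy-4-(methoxymethoxy)benzaldehyde and a 2,6-diprenylated benzoic acid. Low-valent titanium would couple the formyl carbon with the ester carbonyl carbon to give the bis-acetal A2, two deprotections from the target.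
- Merits: the closure is a known route to 2-arylbenzofurans, it is convergent, the reagent ignores isolated alkenes, and no ring ever has to be oxidised to the aromatic level. In that respect it is better than the chosen plan, which must carry out a dehydrogenation next to two prenyl groups.
- Weak points: the hard part of the target is only moved into the acid half of A1. That half is still a benzene ring with five substituents, two prenyl groups flanking the carbon that bears the carboxyl, and two oxygens to differentiate. The ester carbonyl of A1 sits between two ortho prenyl groups, which hinders both the esterification and the reductive coupling; aldehyde self-coupling or reduction could then compete.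
- Comparison: the end game needs acid to remove two acetals, one of them on the oxygen ortho to a prenyl group, so it is no gentler than the chosen one. The chosen plan sets against the missing dehydrogenation that it actually constructs the crowded ring, from two acyclic partners each made in one or two steps.

**Alternative 2:** Three bonds of the aryl ring are cut (C3'–C4', C5'–C6', C2'–C3'). Heating cyclobutenone A3 with methoxyacetylene A4 would give a vinylketene, a [2+2] adduct, a dienylketene and finally, by six-electron electrocyclisation, the silyl-protected target A5.
- Merits: it is the most elegant of the four plans. The ring arrives aromatic, with OH and OMe already different, and the end game is one fluoride deprotection with no acid and no oxidation. On step count after the key step and on mildness of the last step it is better than the chosen plan.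
- Weak points: A3 is a 2,3,4-trisubstituted cyclobutenone with a prenyl group on its sp3 carbon, and there is no short, regiocontrolled way to it; a ketene–alkyne cycloaddition with an unpolarised internal alkyne would be unselective. A4 is volatile and unstable and must be prepared. The thermal cascade passes through two ketenes that each carry a prenyl alkene within reach for intramolecular [2+2] or ene reactions.
- Comparison: the chosen plan offers commercial or one-step partners and ionic reactions of well-understood scope. It accepts three more steps after ring formation in exchange.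

**Alternative 3:** The benzo ring of the benzofuran is cut at C7a–C7 and C5–C6. Irradiation of diazoketone A6 would cause Wolff rearrangement to a furylketene, which closes onto the vinyl group and tautomerises to the 6-hydroxybenzofuran A7.
- Merits: the C6 hydroxyl appears free and in an unambiguous position, so the benzofuranol needs no protecting group.
- Weak points: the step builds the one part of the molecule that can be bought (1 is commercial) and leaves the penta-substituted aryl ring untouched as a substituent of A6. That ring would still have to be made by other means and then attached to a 2,3,5-trisubstituted furan. A diazoketone must also be prepared and photolysed in a molecule with two electron-rich alkenes.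
- Comparison: it is longer and addresses the easy half of the problem. The chosen plan spends two steps on protecting and deprotecting the benzofuranol but puts its key step on the ring that is actually difficult.

Key step: step 6

Assumption: the target has no stereocentre, so compounds 8 and 12–20 are taken as racemates or diastereomer mixtures and their SMILES are written without configuration.

## Route

Step 1
Reactants: 1 benzofuran-6-ol
Product: 2 6-(methoxymethoxy)-1-benzofuran
Conditions: MOMCl, i-Pr2NEt, CH2Cl2, 0 °C to rt
Reagents that add atoms: chloromethyl methyl ether, COCCl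
Why: O-alkylation of the phenol (methoxymethyl ether formation); the acetal is inert to the organolithium, alkoxide, hydroxide and amide bases used later and is the only protecting group of the route.

Step 2
Reactants: 2 6-(methoxymethoxy)-1-benzofuran
Product: 4 6-(methoxymethoxy)-1-benzofuran-2-carbaldehyde, via 2-lithio-6-(methoxymethoxy)-1-benzofuran 3 (not isolated)
Conditions: n-BuLi, THF, −78 °C; DMF, −78 to 0 °C; H2O
Reagents that add atoms: N,N-dimethylformamide, CN(C)C=O
Why: Lithiation of the benzofuran at C2, its most acidic C–H bond, followed by formylation with a formamide; at −78 °C acetal-directed ortho-lithiation at C5 or C7 should not compete.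

Step 3
Reactants: 5 dimethyl (2-oxopropyl)phosphonate; 6 1-bromo-3-methylbut-2-ene (prenyl bromide)
Product: 8 dimethyl (6-methyl-2-oxohept-5-en-3-yl)phosphonate (racemic), via sodium 1-(dimethoxyphosphoryl)prop-1-en-2-olate 7 (not isolated)
Conditions: NaH (1.0 equiv), THF, 0 °C; 6, 0 °C to rt
Reagents that add atoms: none
Why: C-alkylation (SN2) of the beta-ketophosphonate monoanion at its doubly activated carbon by a soft allylic bromide; one equivalent each of base and halide limits dialkylation.

Step 4
Reactants: 4 6-(methoxymethoxy)-1-benzofuran-2-carbaldehyde; 8 dimethyl (6-methyl-2-oxohept-5-en-3-yl)phosphonate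
Product: 9 (3E)-3-{[6-(methoxymethoxy)-1-benzofuran-2-yl]methylidene}-6-methylhept-5-en-2-one
Conditions: LiCl, DBU, MeCN, rt to 40 °C
Reagents that add atoms: none
Why: Horner–Wadsworth–Emmons olefination under Masamune–Roush conditions, expected to place the aryl group trans to the acetyl group (E); a minor Z isomer would be harmless because step 6 destroys this double bond.

Step 5
Reactants: 10 diethyl malonate; 6 1-bromo-3-methylbut-2-ene (prenyl bromide)
Product: 11 diethyl 2-(3-methylbut-2-en-1-yl)propanedioate
Conditions: K2CO3, acetone, reflux (10 in excess)
Reagents that add atoms: none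
Why: Malonic ester alkylation (SN2) with a reactive allylic bromide; excess malonate suppresses the dialkylated product.

Step 6
Reactants: 9 (3E)-3-{[6-(methoxymethoxy)-1-benzofuran-2-yl]methylidene}-6-methylhept-5-en-2-one; 11 diethyl 2-(3-methylbut-2-en-1-yl)propanedioate
Product: 13 ethyl 6-[6-(methoxymethoxy)-1-benzofuran-2-yl]-1,5-bis(3-methylbut-2-en-1-yl)-2,4-dioxocyclohexane-1-carboxylate (mixture of racemic diastereomers), via open-chain Michael adduct 12 (not isolated)
Conditions: 11 (1.3 equiv), NaOEt (1.1 equiv), EtOH, rt then reflux; AcOH, 0 °C
Reagents that add atoms: none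
Why: Ethoxide forms the prenylmalonate anion, a soft stabilised carbanion that adds to the beta carbon of enone 9 (bond C1'–C6'); proton transfer then gives the methyl-ketone enolate of adduct 12, which attacks one of the two ester carbonyls with loss of ethoxide (bond C4'–C5') and so closes the carbocycle. The closest known reaction is the dimedone synthesis, the Michael–Claisen annulation of a malonate with an enone to a cyclohexane-1,3-dione, here with a C-substituted malonate and an alpha-branched enone. The ring closes in the 6-(enolendo)-exo-trig mode, a favoured closure, whereas the enolate at the prenyl-bearing alpha carbon could only form a four-membered ring. Three stereocentres arise (C1, C5 and C6 of the cyclohexane) without control, and none is needed because all three become sp2 carbons of the arene. The step needs 1,4- rather than 1,2-addition, which the soft and reversibly adding malonate anion secures. It also needs the reversible Michael equilibrium to be drained: product 13 is a 1,3-diketone that ethoxide deprotonates at C3, and this enolate formation makes the sequence effectively irreversible and protects the ring against retro-Claisen opening.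

Step 7
Reactants: 13 ethyl 6-[6-(methoxymethoxy)-1-benzofuran-2-yl]-1,5-bis(3-methylbut-2-en-1-yl)-2,4-dioxocyclohexane-1-carboxylate
Product: 15 5-[6-(methoxymethoxy)-1-benzofuran-2-yl]-4,6-bis(3-methylbut-2-en-1-yl)cyclohexane-1,3-dione (mixture of diastereomers), via beta-keto acid 14 (not isolated)
Conditions: KOH, EtOH/H2O, reflux; then AcOH to pH 5, 60 °C
Reagents that add atoms: none
Why: Saponification followed by decarboxylation of the beta-keto acid, as in the dimedone procedure; the dione is present as its enolate under base, which prevents ring cleavage, and buffered acetic acid is too weak to open the aryl acetal.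

Step 8
Reactants: 15 5-[6-(methoxymethoxy)-1-benzofuran-2-yl]-4,6-bis(3-methylbut-2-en-1-yl)cyclohexane-1,3-dione
Product: 16 3-methoxy-5-[6-(methoxymethoxy)-1-benzofuran-2-yl]-4,6-bis(3-methylbut-2-en-1-yl)cyclohex-2-en-1-one (mixture of racemic diastereomers)
Conditions: TMSCHN2, MeOH/toluene, 0 °C to rt
Reagents that add atoms: trimethylsilyldiazomethane, C[Si](C)(C)C=[N+]=[N-]
Why: O-methylation of the acidic enol of a cyclic 1,3-dione by a diazoalkane (vinylogous ester formation) under neutral conditions; the two carbonyl groups of 15 are equivalent, so only one constitution can form.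

Step 9
Reactants: 16 3-methoxy-5-[6-(methoxymethoxy)-1-benzofuran-2-yl]-4,6-bis(3-methylbut-2-en-1-yl)cyclohex-2-en-1-one
Product: 21 5-methoxy-3-[6-(methoxymethoxy)-1-benzofuran-2-yl]-2,4-bis(3-methylbut-2-en-1-yl)phenol, via lithium dienolate 17 (not isolated), via 6-(phenylselanyl) ketone 18 (not isolated), via selenoxide 19 (not isolated), via cyclohexa-2,5-dienone 20 (not isolated)
Conditions: LiN(i-Pr)2, THF, −78 °C; PhSeBr, −78 °C; crude selenide: mCPBA (1.0 equiv), CH2Cl2, −78 °C; i-Pr2NH, −78 °C to rt
Reagents that add atoms: none
Why: Kinetic deprotonation of the vinylogous ester at C6 (the site used in Stork–Danheiser alkylations) gives dienolate 17, which is selenenylated anti to the C5 aryl group; selenoxide 19 then has the C5 hydrogen syn and undergoes selenoxide syn-elimination to dienone 20, the keto tautomer of the phenol, which enolises at once. One equivalent of peracid at −78 °C oxidises selenium faster than the alkenes, and the amine captures benzeneselenenic acid before it can add to the prenyl groups or the new phenol.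

Step 10
Reactants: 21 5-methoxy-3-[6-(methoxymethoxy)-1-benzofuran-2-yl]-2,4-bis(3-methylbut-2-en-1-yl)phenol
Product: 22 2-[3-hydroxy-5-methoxy-2,6-bis(3-methylbut-2-en-1-yl)phenyl]-1-benzofuran-6-ol (CNP0324103.0)
Conditions: HCl (dilute, in MeOH), rt to 40 °C
Reagents that add atoms: none
Why: Acid-catalysed acetal exchange with methanol (methoxymethyl ether cleavage); under dilute, mild conditions protonation of the trisubstituted alkenes, the first event of chroman formation, should be slower than opening of the acetal.

## Compound list

1 | benzofuran-6-ol | Oc1ccc2ccoc2c1 | starting material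
2 | 6-(methoxymethoxy)-1-benzofuran | COCOc1ccc2ccoc2c1 | intermediate
3 | 2-lithio-6-(methoxymethoxy)-1-benzofuran | [Li]c1cc2ccc(OCOC)cc2o1 | intermediate (not isolated)
4 | 6-(methoxymethoxy)-1-benzofuran-2-carbaldehyde | O=Cc1cc2ccc(OCOC)cc2o1 | intermediate
5 | dimethyl (2-oxopropyl)phosphonate | COP(=O)(CC(C)=O)OC | starting material
6 | 1-bromo-3-methylbut-2-ene (prenyl bromide) | CC(C)=CCBr | starting material
7 | sodium 1-(dimethoxyphosphoryl)prop-1-en-2-olate | CC([O-])=CP(=O)(OC)OC.[Na+] | intermediate (not isolated)
8 | dimethyl (6-methyl-2-oxohept-5-en-3-yl)phosphonate, racemic | COP(=O)(OC)C(CC=C(C)C)C(C)=O | intermediate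
9 | (3E)-3-{[6-(methoxymethoxy)-1-benzofuran-2-yl]methylidene}-6-methylhept-5-en-2-one | CC(=O)/C(CC=C(C)C)=C/c1cc2ccc(OCOC)cc2o1 | intermediate
10 | diethyl malonate | CCOC(=O)CC(=O)OCC | starting material
11 | diethyl 2-(3-methylbut-2-en-1-yl)propanedioate | CCOC(=O)C(CC=C(C)C)C(=O)OCC | intermediate
12 | diethyl 2-{2-acetyl-1-[6-(methoxymethoxy)-1-benzofuran-2-yl]-5-methylhex-4-en-1-yl}-2-(3-methylbut-2-en-1-yl)propanedioate, diastereomer mixture | CCOC(=O)C(CC=C(C)C)(C(=O)OCC)C(c1cc2ccc(OCOC)cc2o1)C(CC=C(C)C)C(C)=O | intermediate (not isolated)
13 | ethyl 6-[6-(methoxymethoxy)-1-benzofuran-2-yl]-1,5-bis(3-methylbut-2-en-1-yl)-2,4-dioxocyclohexane-1-carboxylate, diastereomer mixture | CCOC(=O)C1(CC=C(C)C)C(=O)CC(=O)C(CC=C(C)C)C1c1cc2ccc(OCOC)cc2o1 | intermediate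
14 | 6-[6-(methoxymethoxy)-1-benzofuran-2-yl]-1,5-bis(3-methylbut-2-en-1-yl)-2,4-dioxocyclohexane-1-carboxylic acid, diastereomer mixture | OC(=O)C1(CC=C(C)C)C(=O)CC(=O)C(CC=C(C)C)C1c1cc2ccc(OCOC)cc2o1 | intermediate (not isolated)
15 | 5-[6-(methoxymethoxy)-1-benzofuran-2-yl]-4,6-bis(3-methylbut-2-en-1-yl)cyclohexane-1,3-dione, diastereomer mixture | O=C1CC(=O)C(CC=C(C)C)C(c2cc3ccc(OCOC)cc3o2)C1CC=C(C)C | intermediate
16 | 3-methoxy-5-[6-(methoxymethoxy)-1-benzofuran-2-yl]-4,6-bis(3-methylbut-2-en-1-yl)cyclohex-2-en-1-one, diastereomer mixture | COC1=CC(=O)C(CC=C(C)C)C(c2cc3ccc(OCOC)cc3o2)C1CC=C(C)C | intermediate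
17 | lithium 5-methoxy-3-[6-(methoxymethoxy)-1-benzofuran-2-yl]-2,4-bis(3-methylbut-2-en-1-yl)cyclohexa-1,5-dien-1-olate | COC1=CC(O[Li])=C(CC=C(C)C)C(c2cc3ccc(OCOC)cc3o2)C1CC=C(C)C | intermediate (not isolated)
18 | 3-methoxy-5-[6-(methoxymethoxy)-1-benzofuran-2-yl]-4,6-bis(3-methylbut-2-en-1-yl)-6-(phenylselanyl)cyclohex-2-en-1-one | COC1=CC(=O)C(CC=C(C)C)([Se]c2ccccc2)C(c2cc3ccc(OCOC)cc3o2)C1CC=C(C)C | intermediate (not isolated)
19 | 6-(benzeneseleninyl)-3-methoxy-5-[6-(methoxymethoxy)-1-benzofuran-2-yl]-4,6-bis(3-methylbut-2-en-1-yl)cyclohex-2-en-1-one | COC1=CC(=O)C(CC=C(C)C)([Se](=O)c2ccccc2)C(c2cc3ccc(OCOC)cc3o2)C1CC=C(C)C | intermediate (not isolated)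
20 | 3-methoxy-5-[6-(methoxymethoxy)-1-benzofuran-2-yl]-4,6-bis(3-methylbut-2-en-1-yl)cyclohexa-2,5-dien-1-one, racemic | COC1=CC(=O)C(CC=C(C)C)=C(c2cc3ccc(OCOC)cc3o2)C1CC=C(C)C | intermediate (not isolated)
21 | 5-methoxy-3-[6-(methoxymethoxy)-1-benzofuran-2-yl]-2,4-bis(3-methylbut-2-en-1-yl)phenol | COc1cc(O)c(CC=C(C)C)c(-c2cc3ccc(OCOC)cc3o2)c1CC=C(C)C | intermediate
22 | 2-[3-hydroxy-5-methoxy-2,6-bis(3-methylbut-2-en-1-yl)phenyl]-1-benzofuran-6-ol (CNP0324103.0) | COc1cc(O)c(CC=C(C)C)c(-c2cc3ccc(O)cc3o2)c1CC=C(C)C | target

## Step count and risks

Total: 10 steps. Longest linear sequence: 8 steps from benzofuran-6-ol 1 (steps 1, 2, 4, 6, 7, 8, 9, 10). Steps 3 and 5 are one-step side branches.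

**Step 6 (key step).** The conjugate addition may stall. A tertiary malonate carbanion has to create a quaternary carbon next to a tertiary one on an alpha-branched, beta-heteroaryl enone, so the Michael equilibrium may lie on the side of the components, and retro-addition or ethoxide-induced retro-aldol cleavage of 9 could outrun ring closure.
Fallback: set out from 9 and use unsubstituted diethyl malonate 10 under the same ethoxide conditions. Being less hindered and more acidic, it should give ethyl 6-[6-(methoxymethoxy)-1-benzofuran-2-yl]-5-(3-methylbut-2-en-1-yl)-2,4-dioxocyclohexane-1-carboxylate F1. The missing prenyl group is then introduced by dianion alkylation: two equivalents of LiN(i-Pr)2 in THF deprotonate first C3 and then the ester-bearing carbon, and the second, more reactive site is alkylated by 6. This returns to the route at 13.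

**Step 9.** The selenoxide may eliminate toward the side-chain CH2 of the C6 prenyl group (allylic hydrogens, freely rotating) instead of toward the ring C5–H, giving an exocyclic dienone that does not tautomerise to the phenol. Selenium electrophiles may also add to the prenyl alkenes.
Fallback: set out from 16. Trap dienolate 17 with TBSCl (THF/DMPU) as tert-butyl({5-methoxy-3-[6-(methoxymethoxy)-1-benzofuran-2-yl]-2,4-bis(3-methylbut-2-en-1-yl)cyclohexa-1,5-dien-1-yl}oxy)dimethylsilane F2. F2 is a cyclohexa-1,3-diene, and one equivalent of DDQ with 2,6-lutidine in CH2Cl2 at 0 °C should abstract hydride from either ring sp3 carbon, both of which lead to the same arenium ion. This gives the aryl silyl ether tert-butyl{5-methoxy-3-[6-(methoxymethoxy)-1-benzofuran-2-yl]-2,4-bis(3-methylbut-2-en-1-yl)phenoxy}dimethylsilane F3. The phenol stays masked while the quinone is present. TBAF in THF then returns to the route at 21.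

**Step 10.** Acid may protonate the C2' prenyl alkene, and capture of the cation by the neighbouring C3' hydroxyl would close a 2,2-dimethylchroman; addition of HCl or methanol to the alkenes is the related side process.
Fallback: set out from 21 and remove the internal nucleophile first. Acetylation (Ac2O, pyridine) gives 5-methoxy-3-[6-(methoxymethoxy)-1-benzofuran-2-yl]-2,4-bis(3-methylbut-2-en-1-yl)phenyl acetate F4. The acetal is then opened under aprotic Lewis-acid conditions (ZnBr2, n-PrSH, CH2Cl2, 0 °C) to 3-(6-hydroxy-1-benzofuran-2-yl)-5-methoxy-2,4-bis(3-methylbut-2-en-1-yl)phenyl acetate F5. Methanolysis (K2CO3, MeOH, rt) returns to the route at 22.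

**Step 4.** The carbanion of the alpha-branched phosphonate 8 is hindered and the heteroaryl aldehyde is electron-rich, so the olefination may be slow and incomplete; dialkylation in step 3 would reduce the supply of 8 further.
Fallback: set out from 4 and avoid the phosphonate. A Morita–Baylis–Hillman reaction with but-3-en-2-one (DABCO) gives 3-{hydroxy[6-(methoxymethoxy)-1-benzofuran-2-yl]methyl}but-3-en-2-one F6. Acetylation (Ac2O, DMAP) gives 1-[6-(methoxymethoxy)-1-benzofuran-2-yl]-2-methylidene-3-oxobutyl acetate F7. SN2' substitution with (2-methylprop-1-enyl)magnesium bromide and catalytic CuI in THF at −78 °C installs the prenyl chain and the trisubstituted double bond together, returning to the route at 9.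

**Step 7.** Saponification may be incomplete, because the ester carbonyl sits on a quaternary carbon next to the anionic dione enolate and is shielded from hydroxide.
Fallback: set out from 13 and use Krapcho dealkoxycarbonylation (LiCl, wet DMSO, 150 °C). Chloride attacks the ethyl group instead of the hindered carbonyl, and the carboxylate loses CO2 under neutral conditions, returning to the route at 15 without a new compound.

## Further compounds

F1 | step 6 | ethyl 6-[6-(methoxymethoxy)-1-benzofuran-2-yl]-5-(3-methylbut-2-en-1-yl)-2,4-dioxocyclohexane-1-carboxylate (diastereomer mixture) | CCOC(=O)C1C(=O)CC(=O)C(CC=C(C)C)C1c1cc2ccc(OCOC)cc2o1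
F2 | step 9 | tert-butyl({5-methoxy-3-[6-(methoxymethoxy)-1-benzofuran-2-yl]-2,4-bis(3-methylbut-2-en-1-yl)cyclohexa-1,5-dien-1-yl}oxy)dimethylsilane (diastereomer mixture) | COC1=CC(O[Si](C)(C)C(C)(C)C)=C(CC=C(C)C)C(c2cc3ccc(OCOC)cc3o2)C1CC=C(C)C
F3 | step 9 | tert-butyl{5-methoxy-3-[6-(methoxymethoxy)-1-benzofuran-2-yl]-2,4-bis(3-methylbut-2-en-1-yl)phenoxy}dimethylsilane | COc1cc(O[Si](C)(C)C(C)(C)C)c(CC=C(C)C)c(-c2cc3ccc(OCOC)cc3o2)c1CC=C(C)C
F4 | step 10 | 5-methoxy-3-[6-(methoxymethoxy)-1-benzofuran-2-yl]-2,4-bis(3-methylbut-2-en-1-yl)phenyl acetate | COc1cc(OC(C)=O)c(CC=C(C)C)c(-c2cc3ccc(OCOC)cc3o2)c1CC=C(C)C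
F5 | step 10 | 3-(6-hydroxy-1-benzofuran-2-yl)-5-methoxy-2,4-bis(3-methylbut-2-en-1-yl)phenyl acetate | COc1cc(OC(C)=O)c(CC=C(C)C)c(-c2cc3ccc(O)cc3o2)c1CC=C(C)C
F6 | step 4 | 3-{hydroxy[6-(methoxymethoxy)-1-benzofuran-2-yl]methyl}but-3-en-2-one (racemic) | CC(=O)C(=C)C(O)c1cc2ccc(OCOC)cc2o1
F7 | step 4 | 1-[6-(methoxymethoxy)-1-benzofuran-2-yl]-2-methylidene-3-oxobutyl acetate (racemic) | CC(=O)OC(C(=C)C(C)=O)c1cc2ccc(OCOC)cc2o1
F0 | step 7 | none | none
A1 | alternative 1 | 2-formyl-5-(methoxymethoxy)phenyl 3-methoxy-5-(methoxymethoxy)-2,6-bis(3-methylbut-2-en-1-yl)benzoate | O=Cc1ccc(OCOC)cc1OC(=O)c1c(CC=C(C)C)c(OCOC)cc(OC)c1CC=C(C)C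
A2 | alternative 1 | 6-(methoxymethoxy)-2-[3-methoxy-5-(methoxymethoxy)-2,6-bis(3-methylbut-2-en-1-yl)phenyl]-1-benzofuran | COCOc1ccc2cc(-c3c(CC=C(C)C)c(OCOC)cc(OC)c3CC=C(C)C)oc2c1
A3 | alternative 2 | 3-{6-[(tert-butyldimethylsilyl)oxy]-1-benzofuran-2-yl}-2,4-bis(3-methylbut-2-en-1-yl)cyclobut-2-en-1-one (racemic) | O=C1C(CC=C(C)C)=C(c2cc3ccc(O[Si](C)(C)C(C)(C)C)cc3o2)C1CC=C(C)C
A4 | alternative 2 | methoxyacetylene (methoxyethyne) | COC#C
A5 | alternative 2 | 3-{6-[(tert-butyldimethylsilyl)oxy]-1-benzofuran-2-yl}-5-methoxy-2,4-bis(3-methylbut-2-en-1-yl)phenol | COc1cc(O)c(CC=C(C)C)c(-c2cc3ccc(O[Si](C)(C)C(C)(C)C)cc3o2)c1CC=C(C)C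
A6 | alternative 3 | 2-diazo-1-{3-ethenyl-5-[3-methoxy-5-(methoxymethoxy)-2,6-bis(3-methylbut-2-en-1-yl)phenyl]furan-2-yl}ethan-1-one | [N-]=[N+]=CC(=O)c1oc(-c2c(CC=C(C)C)c(OCOC)cc(OC)c2CC=C(C)C)cc1C=C
A7 | alternative 3 | 2-[3-methoxy-5-(methoxymethoxy)-2,6-bis(3-methylbut-2-en-1-yl)phenyl]-1-benzofuran-6-ol | Oc1ccc2cc(-c3c(CC=C(C)C)c(OCOC)cc(OC)c3CC=C(C)C)oc2c1
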